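(The runs come from a simulation for substances that don't exist; scatter was added.)

The closed, stirred vessel held L and the catalyst Z at 5 °C, and Monday's readings of it stopped at 8.00 min; Friday's run was the same charge, colder.

| setting | Monday's | Friday's | flask |
|---|---|---|---|
| L | 2.5 M | 2.5 M | 2.5 M |
| Z | 4.8 mol% | 4.8 mol% | 4.8 mol% |
| temperature | 5 °C | −10 °C | 5 °C |
| remark | the very flask that is asked about, followed so far | run made earlier |  |
| time |  |  | 10 min |

| run | time / min | Q / % | L / % |
|---|---|---|---|
| Monday's | 0.667 | 5.5 | 63.3 |
| Monday's | 2.00 | 11.5 | 26.0 |
| Monday's | 4.00 | 12.8 | 8.0 |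
| Monday's | 6.00 | 12.9 | 2.9 |
| Monday's | 8.00 | 13.0 | 0.8 |
| Friday's | 1.33 | 2.1 | 86.4 |
| Friday's | 4.00 | 6.2 | 64.2 |
| Friday's | 8.00 | 11.0 | 42.2 |
| Friday's | 12.0 | 11.2 | 27.3 |
| Friday's | 15.0 | 11.8 | 19.4 |

(readings scatter by 0.5 percentage points)

- eta: at 10 min raise the temperature by 20 K, then wait 5.0 min
- delta: change nothing and wait 5.0 min more
- beta: at 10 min add Z, 50.0 % of the amount charged, then wait 5.0 min

- Q, in percent of the L first charged, at 10 min
- what to do for the largest gain in Q; "none" if nothing gains more than 2 percentage points (eta / delta / beta / none)
- Q present, in percent of the L first charged, after delta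
- Q present, in percent of the L first charged, after beta

- additions bring no volume worth counting
- the numbers in the tables scatter by 0.5 percentage points (one standard deviation)
- a reading or a percentage of Q counts all its forms, free or not
- a reading of L is of its free form alone

In Monday's flask Q had stood still since 4.00 min, so I put it near 13.0 % at 10 min. Waiting looked useless, and the question was what new Z could do. My first estimate was a count: 2.71 Q per Z charged, so the added Z would bring 6.5 percentage points.

But that charge of Z began with nothing to work on, if Q comes from the unseen part W, the L charged that is neither L nor Q. W stood at 86.2 % by 8.00 min. So I compared rates instead. The pull p is Q's rate divided by the mean W of a span, a pseudo-first-order constant. It was 0.529 min⁻¹ in the first span and 0.0961 min⁻¹ in the second, whose middles lie 1.00 min apart. So p decayed at 1.71 min⁻¹; L fell at 0.668 min⁻¹, slower than that. On that reading 10 min lay 24.7 half-lives of p past the start, so I expected delta and eta to gain nothing.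

Summing p over its life gave 0.547, the reach R of a charge of Z: at this temperature and concentration, a charge added to a standing W turns the share 1 − exp(−R) of it into Q.

The objection was that W may be dead. In Friday's run, though, Q gained per L consumed was 0.154 in the first span and 0.218 in the third; the later figure is higher, which suggests a store filling, though thinly against the scatter of 0.5 points. I committed to beta: R scaled by 50.0 % gave a gain of 21 points.

The forecast put Q at 13 % at 10 min, 13 % after delta and 13.1 % after beta, and its choice was none. Its ground was “Fresh Z could restart Q formation, but there is almost no L left to convert.”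

The flask gave 12.7 %, 12.7 % after delta, 12.7 % after eta and 31.5 % after beta, so the choice was beta.

    L → J (k = 0.0109 s⁻¹, Ea = 73.0 kJ mol⁻¹)
    Z + J → Z + Q (k = 0.136 M⁻¹ s⁻¹, Ea = 60.0 kJ mol⁻¹)
    Z + Q → Z + G (k = 0.0545 M⁻¹ s⁻¹, Ea = 42.0 kJ mol⁻¹)
    Z → X (k = 0.0286 s⁻¹, Ea = 66.0 kJ mol⁻¹)
    L + Q ⇌ E, settled at all times (K = 0.260 M⁻¹, ΔH = 31.0 kJ mol⁻¹)
    (constants at 5 °C)

In this flask Z went to X with half of that step's turnover up to 10 min done by 0.405 min, while L went to J with half done by 1.08 min, and Z + J → Z + Q had 99.9 % of its turnover up to 10 min behind it at 5.00 min. At 10 min J stood at 86.5 % of the L charged and Z at 0 % of the catalyst charged, and the added Z gained 19 points where the reach had given 21 points.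

The neighbour charged with 0.62 M of L, at the same loading, holds Z at a quarter of this flask's concentration, so my estimate of its reach is 0.136 and Q, scaled with R, comes to 3.23 % of its own L charged. Computed, that neighbour gives 3.69 %.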